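The readings were computed with made-up constants; scatter was added.

Per unit of substrate lost, I ask what turns up as product, and I call the loss that does not, divided by the product, the waste odds: the selectivity factor turned upside down. The three flasks have the same charges and differ in what is fed.

| flask | substrate | reagent | catalyst | remark | time |
|---|---|---|---|---|---|
| north-east | 0.10 M | 0.12 M | 0.10 mM | run made earlier |  |
| south | 0.10 M | 0.060 M | 0.10 mM | run made earlier |  |
| north-west | 0.10 M | 0.090 M | 0.10 mM | run made earlier |  |
| north | 0.20 M | 0.12 M | 0.10 mM | run made earlier |  |
| larch | 0.10 M | 0.120 M (fed, over 25 min) | 0.10 mM | all else is in the flask from the start; the feed brings no volume worth counting | 1.0 h |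
| ash | 0.10 M (fed, over 25 min) | 0.120 M | 0.10 mM | all else is in the flask from the start; the feed brings no volume worth counting | 1.0 h |
| oak | 0.10 M | 0.120 M | 0.10 mM | everything together at the start | 1.0 h |

| run | time / min | product / % | substrate / % |
|---|---|---|---|
| north-east | 5.00 | 13 | 58 |
| north-east | 15.0 | 32 | 27 |
| north-east | 30.0 | 42 | 11 |
| north-east | 40.0 | 43 | 6 |
| north-east | 60.0 | 49 | 3 |
| south | 5.00 | 6 | 66 |
| south | 15.0 | 17 | 34 |
| south | 30.0 | 27 | 17 |
| south | 40.0 | 24 | 13 |
| south | 60.0 | 30 | 8 |
| north-west | 5.00 | 9 | 61 |
| north-west | 15.0 | 25 | 29 |
| north-west | 30.0 | 32 | 12 |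
| north-west | 40.0 | 35 | 11 |
| north-west | 60.0 | 41 | 2 |
| north | 5.00 | 10 | 47 |
| north | 10.0 | 16 | 27 |
| north | 15.0 | 18 | 19 |
| north | 30.0 | 22 | 5 |
| north | 60.0 | 28 | 4 |

(scatter of a reading: 1.5 percentage points)

- the flask that comes out highest in amount of product, in percent of the substrate charged, or "all alike" when all lie within 1.5 percentage points (larch / ash / oak / all alike)
- product at the end, in percent of the substrate charged, larch
- product at the end, in percent of the substrate charged, ash
- product at the end, in percent of the substrate charged, oak

- a reading or a percentage of product counts all its forms, free or not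

The north-east run has oak's recipe, so it serves as my clock. Up to 5.00 min it loses 0.0840 min⁻¹ of the substrate charge, of which 0.0260 min⁻¹ appears as product. From there to 15.0 min the product speed falls by a factor 1.37, but the waste speed falls by 4.83. The waste odds therefore read 2.23 on the first stretch and 0.632 on the second, where the fraction left falls from 58% to 27%. The south run, with half the reagent, reads 4.67 on its first stretch, twice the north-east value, so I divide the odds by the reagent present. Each stretch then yields its substrate loss over one plus its odds.

For oak I take the north-east end reading, 49%. Ash's feed of 0.0400 min⁻¹ is slower than the first-stretch loss and faster than the second, so I give ash the second-stretch odds throughout on a loss of 94.0% of its charge, and reckon 57.6%. In larch, on the north-east clock, the reagent fed at mid-stretch is 0.100 of its charge, then 0.400, against about the whole charge, then 0.812 of it, present in north-east. The odds become 22.3 and 1.28. With north-east's later gain added, I reckon larch at 32.4%, so I rank ash first.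

The forecast, a little apart from me, names ash, with 35% for larch, 55% for ash and 48% for oak, holding that “Larch starves the reagent early, so substrate is wasted”.

The flasks give ash as highest: larch 32.5%, ash 53.1%, oak 46.9%.

    substrate + reagent + catalyst → product + catalyst, rate k1*[substrate]*[reagent]*[catalyst]/(1 + ([substrate]/sat1)) (0.0800 M, k = 110 M⁻² s⁻¹)
    catalyst + product ⇌ idle complex (K = 41.0 M⁻¹, k = 0.00570 M⁻¹ s⁻¹)
    2 substrate → homo dimer (k = 0.00790 M⁻¹ s⁻¹)

Idle complex counts as product, and in oak free product's half-life on the path into it, forward step alone, the other concentrations as charged, is 14 d, long against 1.0 h. The neighbour of larch charged with 0.060 M substrate starts at 0.600 of larch's charge, about the north-east level after the first stretch, so I begin it on the second. That stretch takes the first 10.0 min of the feed, with 0.200 of the reagent fed at its middle, so the odds are 2.57. Adding north-east's later gain and rescaling to the smaller charge, I get 42.8%. That flask holds 45.3% product, all its forms counted, at 1.00 h, with 3.38% of its substrate left.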